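Everything rests on cutting the pyran ring fused to ring B at its O–C(CH3)2 bond. This unveils a (Z)-o-quinone methide and, behind it, an aryl 1,1-dimethylpropargyl ether. Heating that monocyclic ether, made from isovanillin, runs a [3,3]/enolisation/[1,5]-H/oxa-6π cascade that forms the C3'–vinyl bond and then the O4'–C(CH3)2 bond in one operation. The step exploits the substitution of ring B. The C5' methoxy group blocks one ortho carbon, so only C3' accepts the chain, and the MOM cap on O2' leaves O4' as the only oxygen able to close. Directed metalation at C1' and Negishi coupling with a 3-iodochromone then attach rings A and C.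

Key step: step 4

Remark on the chemistry: the target holds no stereocentre. Its only stereo element, the cis C=C of the pyran ring, is fixed by the ring, so no enantiomer has to be selected.

**Step 1**
Reactants: 1 isovanillin (3-hydroxy-4-methoxybenzaldehyde); 2 3-chloro-3-methylbut-1-yne
Product: 3 4-methoxy-3-[(2-methylbut-3-yn-2-yl)oxy]benzaldehyde
Conditions: CuCl2·2H2O (cat.), DBU, MeCN, 0 °C to rt
Reagents that add atoms: 3-chloro-3-methylbut-1-yne (2), CC(C)(Cl)C#C
Why: Copper-catalysed O-propargylation of a phenol with a tertiary propargylic chloride runs through a copper allenylidene-type electrophile and should give the hindered tertiary aryl ether without touching the aldehyde.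

**Step 2**
Reactants: 3 4-methoxy-3-[(2-methylbut-3-yn-2-yl)oxy]benzaldehyde
Product: 5 4-methoxy-3-[(2-methylbut-3-yn-2-yl)oxy]phenol, via aryl formate 4 (not isolated)
Conditions: mCPBA, CH2Cl2, 0 °C to rt; then K2CO3 (cat.), MeOH, rt
Reagents that add atoms: mCPBA, OOC(=O)c1cccc(Cl)c1
Why: In this Baeyer–Villiger oxidation the aryl group, made electron-rich by the para methoxy group, should migrate in preference to hydrogen, the terminal alkyne is inert to the peracid, and methanolysis of the formate frees the phenol.

**Step 3**
Reactants: 5 4-methoxy-3-[(2-methylbut-3-yn-2-yl)oxy]phenol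
Product: 6 1-methoxy-4-(methoxymethoxy)-2-[(2-methylbut-3-yn-2-yl)oxy]benzene
Conditions: MOMCl, iPr2NEt, CH2Cl2, 0 °C to rt
Reagents that add atoms: chloromethyl methyl ether (MOMCl), COCCl
Why: Standard O-alkylation of the only free phenol gives an acetal that caps the future O2', is stable to heat and base, and later directs the metalation.

**Step 4**
Reactants: 6 1-methoxy-4-(methoxymethoxy)-2-[(2-methylbut-3-yn-2-yl)oxy]benzene
Product: 10 8-methoxy-5-(methoxymethoxy)-2,2-dimethyl-2H-chromene, via allenyl dienone 7 (not isolated), via allenylphenol 8 (not isolated), via o-quinone methide 9 (not isolated)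
Conditions: PhNEt2, 170 °C, Ar
Reagents that add atoms: none
Why: Heating triggers an aromatic propargyl Claisen [3,3] shift that breaks the ether O–C bond and joins the alkyne terminus to the free ortho carbon (future C3'), giving allenyl dienone 7, which enolises to allenylphenol 8. A [1,5]-H shift from the phenol O–H to the central allene carbon then gives the (Z)-o-quinone methide 9, and a thermally allowed disrotatory oxa-6π electrocyclisation joins the carbonyl oxygen to the C(CH3)2 terminus, closing the six-membered pyran ring and restoring aromaticity. The closest known reaction type is the thermal rearrangement of aryl 1,1-dimethylpropargyl ethers to 2,2-dimethyl-2H-chromenes. No stereocentre is formed, and the new ring alkene can only be cis. The step needs selectivity both for the carbon that is attacked and for the oxygen that closes: the methoxy group occupies the other ortho carbon, so a shift to that site is an unproductive, reversible dead end, and the MOM group leaves only the migrating oxygen with a proton for the [1,5]-H shift. The geminal methyl groups accelerate the [3,3] step, and the weakly basic solvent assists enolisation and keeps the acetal intact.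

**Step 5**
Reactants: 11 2,4-dihydroxyacetophenone
Product: 12 2-hydroxy-4-(methoxymethoxy)acetophenone
Conditions: MOMCl (1 equiv), K2CO3, acetone, rt
Reagents that add atoms: chloromethyl methyl ether (MOMCl), COCCl
Why: This O-alkylation should be selective because the 2-OH is locked in a hydrogen bond to the ketone, so only the more acidic and accessible 4-OH reacts.

**Step 6**
Reactants: 12 2-hydroxy-4-(methoxymethoxy)acetophenone
Product: 13 (E)-3-(dimethylamino)-1-[2-hydroxy-4-(methoxymethoxy)phenyl]prop-2-en-1-one
Conditions: DMF-DMA, neat, 95 °C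
Reagents that add atoms: N,N-dimethylformamide dimethyl acetal, COC(OC)N(C)C
Why: Condensation of the methyl ketone with the amide acetal (enaminone formation) installs the future C2 as the conjugated (E)-enaminone, the thermodynamically preferred geometry.

**Step 7**
Reactants: 13 (E)-3-(dimethylamino)-1-[2-hydroxy-4-(methoxymethoxy)phenyl]prop-2-en-1-one
Product: 14 3-iodo-7-(methoxymethoxy)-4H-chromen-4-one
Conditions: I2, pyridine, CHCl3, rt
Reagents that add atoms: iodine, II
Why: In this iodocyclisation the enaminone α-carbon is iodinated, the phenol adds to the iminium carbon and dimethylamine is lost, while pyridine buffers the acid so that the MOM ether should survive.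

**Step 8**
Reactants: 10 8-methoxy-5-(methoxymethoxy)-2,2-dimethyl-2H-chromene; 14 3-iodo-7-(methoxymethoxy)-4H-chromen-4-one
Product: 17 7-(methoxymethoxy)-3-[8-methoxy-5-(methoxymethoxy)-2,2-dimethyl-2H-chromen-6-yl]-4H-chromen-4-one, via aryllithium 15 (not isolated), via arylzinc chloride 16 (not isolated)
Conditions: n-BuLi, TMEDA, THF, 0 °C; ZnCl2, THF, 0 °C to rt; then 14, Pd(OAc)2 (cat.), SPhos (cat.), THF, 50 °C
Reagents that add atoms: n-BuLi, [Li]CCCC, and ZnCl2, Cl[Zn]Cl (they put Li and ZnCl into 15 and 16 only; none of their atoms stays in 17)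
Why: Directed ortho-metalation should occur next to the chelating OMOM group (a stronger director than OMe), and transmetalation to zinc gives a soft nucleophile that should undergo Negishi cross-coupling with the 3-iodochromone without adding to its electrophilic C2.

**Step 9**
Reactants: 17 7-(methoxymethoxy)-3-[8-methoxy-5-(methoxymethoxy)-2,2-dimethyl-2H-chromen-6-yl]-4H-chromen-4-one
Product: 18 7-hydroxy-3-(5-hydroxy-8-methoxy-2,2-dimethyl-2H-chromen-6-yl)-4H-chromen-4-one (target)
Conditions: HCl (cat.), MeOH, 45 °C
Reagents that add atoms: none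
Why: Acid-catalysed transacetalisation to methanol should remove both aryl MOM ethers in one operation under conditions that the methyl ether, the chromone and the 2,2-dimethylchromene normally tolerate.

**Compound list**
1 | isovanillin | COc1ccc(C=O)cc1O | starting material
2 | 3-chloro-3-methylbut-1-yne | CC(C)(Cl)C#C | starting material
3 | 4-methoxy-3-[(2-methylbut-3-yn-2-yl)oxy]benzaldehyde | COc1ccc(C=O)cc1OC(C)(C)C#C | intermediate
4 | 4-methoxy-3-[(2-methylbut-3-yn-2-yl)oxy]phenyl formate (not isolated) | COc1ccc(OC=O)cc1OC(C)(C)C#C | intermediate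
5 | 4-methoxy-3-[(2-methylbut-3-yn-2-yl)oxy]phenol | COc1ccc(O)cc1OC(C)(C)C#C | intermediate
6 | 1-methoxy-4-(methoxymethoxy)-2-[(2-methylbut-3-yn-2-yl)oxy]benzene | COCOc1ccc(OC)c(OC(C)(C)C#C)c1 | intermediate
7 | 2-methoxy-5-(methoxymethoxy)-6-(3-methylbuta-1,2-dienyl)cyclohexa-2,4-dien-1-one (racemic, transient, not isolated) | O=C1C(OC)=CC=C(OCOC)C1C=C=C(C)C | intermediate
8 | 6-methoxy-3-(methoxymethoxy)-2-(3-methylbuta-1,2-dienyl)phenol (not isolated) | COCOc1ccc(OC)c(O)c1C=C=C(C)C | intermediate
9 | (6Z)-2-methoxy-5-(methoxymethoxy)-6-(3-methylbut-2-enylidene)cyclohexa-2,4-dien-1-one (not isolated) | O=C1C(OC)=CC=C(OCOC)/C1=C/C=C(C)C | intermediate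
10 | 8-methoxy-5-(methoxymethoxy)-2,2-dimethyl-2H-chromene | COCOc1ccc(OC)c2c1C=CC(C)(C)O2 | intermediate
11 | 2,4-dihydroxyacetophenone | CC(=O)c1ccc(O)cc1O | starting material
12 | 2-hydroxy-4-(methoxymethoxy)acetophenone | CC(=O)c1ccc(OCOC)cc1O | intermediate
13 | (E)-3-(dimethylamino)-1-[2-hydroxy-4-(methoxymethoxy)phenyl]prop-2-en-1-one | CN(C)/C=C/C(=O)c1ccc(OCOC)cc1O | intermediate
14 | 3-iodo-7-(methoxymethoxy)-4H-chromen-4-one | COCOc1ccc2c(c1)occ(I)c2=O | intermediate
15 | [8-methoxy-5-(methoxymethoxy)-2,2-dimethyl-2H-chromen-6-yl]lithium (not isolated) | COCOc1c([Li])cc(OC)c2c1C=CC(C)(C)O2 | intermediate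
16 | [8-methoxy-5-(methoxymethoxy)-2,2-dimethyl-2H-chromen-6-yl]zinc chloride (not isolated) | COCOc1c([Zn]Cl)cc(OC)c2c1C=CC(C)(C)O2 | intermediate
17 | 7-(methoxymethoxy)-3-[8-methoxy-5-(methoxymethoxy)-2,2-dimethyl-2H-chromen-6-yl]-4H-chromen-4-one | COCOc1ccc2c(c1)occ(-c1cc(OC)c3c(c1OCOC)C=CC(C)(C)O3)c2=O | intermediate
18 | 7-hydroxy-3-(5-hydroxy-8-methoxy-2,2-dimethyl-2H-chromen-6-yl)-4H-chromen-4-one | COc1cc(-c2coc3cc(O)ccc3c2=O)c(O)c2c1OC(C)(C)C=C2 | target

Total step count: 9. Longest linear sequence: 6 (steps 1, 2, 3, 4, 8, 9).

**Steps most likely to fail**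

Step 8. Deprotonation may be unselective between the positions next to OMOM and next to OMe. The butyllithium may also add to the styrene-type alkene of the chromene at 0 °C. The fallback replaces C–H metalation by halogen–metal exchange and sets out from 6.
- Electrophilic bromination of 6 (NBS, MeCN, 0 °C) should go to the carbon ortho to OMOM and para to the propargyl ether oxygen. This gives 1-bromo-5-methoxy-2-(methoxymethoxy)-4-[(2-methylbut-3-yn-2-yl)oxy]benzene F1.
- The same thermal cascade (PhNEt2, 170 °C) converts F1 into 6-bromo-8-methoxy-5-(methoxymethoxy)-2,2-dimethyl-2H-chromene F2.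
- Br–Li exchange on F2 (n-BuLi, THF, −78 °C) is site-defined and fast at low temperature. It comes back to the route at 15, which is carried on with ZnCl2 and 14 to 17.

Step 4. The [3,3] shift has to reach a carbon flanked by two oxygen substituents. At the temperature required, loss of the tertiary propargyl group by elimination may compete. The fallback moves to the allyl oxidation level with a biomimetic oxidative closure and sets out from 6.
- Semihydrogenation of 6 (H2, Lindlar catalyst, quinoline, EtOAc) gives the 1,1-dimethylallyl ether 1-methoxy-4-(methoxymethoxy)-2-[(2-methylbut-3-en-2-yl)oxy]benzene F3.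
- The aromatic Claisen rearrangement of F3 runs at a much lower temperature (toluene, 110 °C). It gives 6-methoxy-3-(methoxymethoxy)-2-(3-methylbut-2-enyl)phenol F4.
- Dehydrogenation of F4 with DDQ (toluene, 80 °C) forms the same o-quinone methide 9, which closes by oxa-6π electrocyclisation. The fallback comes back to the route at 10.

Step 9. Brønsted acid may add methanol across the chromene alkene. It may also open and re-close the pyranone of the 2'-hydroxyisoflavone before both acetals are gone. The fallback exchanges the acetals for silyl ethers without free acid and sets out from 17.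
- TMSOTf and 2,2'-bipyridyl (MeCN, 0 °C to rt) convert both aryl MOM ethers of 17 into the bis(trimethylsilyl) ether F5.
- Water is then added at neutral pH to hydrolyse the silyl ethers of F5. The fallback comes back to the route at 18.

**Further compounds**
F1 | step 8 | 1-bromo-5-methoxy-2-(methoxymethoxy)-4-[(2-methylbut-3-yn-2-yl)oxy]benzene | COCOc1cc(OC(C)(C)C#C)c(OC)cc1Br
F2 | step 8 | 6-bromo-8-methoxy-5-(methoxymethoxy)-2,2-dimethyl-2H-chromene | COCOc1c(Br)cc(OC)c2c1C=CC(C)(C)O2
F3 | step 4 | 1-methoxy-4-(methoxymethoxy)-2-[(2-methylbut-3-en-2-yl)oxy]benzene | COCOc1ccc(OC)c(OC(C)(C)C=C)c1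
F4 | step 4 | 6-methoxy-3-(methoxymethoxy)-2-(3-methylbut-2-enyl)phenol | COCOc1ccc(OC)c(O)c1CC=C(C)C
F5 | step 9 | 3-[8-methoxy-2,2-dimethyl-5-(trimethylsilyloxy)-2H-chromen-6-yl]-7-(trimethylsilyloxy)-4H-chromen-4-one | C[Si](C)(C)Oc1ccc2c(c1)occ(-c1cc(OC)c3c(c1O[Si](C)(C)C)C=CC(C)(C)O3)c2=O
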